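## The problem

The target 15 is an achiral 1,4-naphthoquinone. Ring A is the quinone ring (C1–C4, C4a, C8a) with a methoxy group at C2. Ring B is the benzo ring, with a methoxy group at C6 and a 3,4-dimethoxyphenyl group (ring C) at C8, peri to the C1 carbonyl. There are no stereocentres, and ring C has no ortho substituent, so nothing stereochemical has to be set or can be used for control; the difficulty is regiochemical. Three relationships must be fixed: the C2 methoxy group must sit beside the carbonyl that is peri to ring C (the 2,8- and not the 3,8-isomer), the ring B methoxy group must be meta to the aryl group, and the biaryl bond must be made at a peri-hindered carbon. Adding methoxide late to a 6,8-disubstituted naphthoquinone would not separate C2 from C3 reliably, because the remote ring B substituents bias the two enone termini only weakly. The methoxyquinone is a vinylogous ester that nucleophiles and reductants attack, so it should appear in the last step; the electron-rich naphthol before it is air-sensitive and the silyl enol ether used on the way is acid-sensitive. The enabling feature is that ring A is a 1-indanone plus one carbon. C1, C3, C4, C4a and C8a form the five-membered ring of a 7-aryl-5-methoxyindan-1-one whose carbonyl carbon is already bonded to C8a next to the aryl-bearing C8. The missing atom C2 lies between the carbonyl carbon and the α-carbon, which is the enol ether bond into which a dihalocarbene inserts.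

## Retrosynthesis

Naphthalene locants of 15 are used for ring positions; indanone locants are used in the names of the indanones.

**15 to 14.** The C4=O bond is removed first, leading to naphthol 14, which has the free hydroxyl at C1, the methoxy group at C2 and C4 as the only open position para to oxygen. This is preferred to unmasking a 1,4-dimethoxyarene, where an oxidative demethylation would have to choose ring A over the equally electron-rich ring C. It is also preferred to adding methoxide to a preformed quinone, which leaves C2 against C3 open. The forward step must be a para-selective phenol-to-quinone oxidation that spares three aryl methyl ethers.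

**14 to 12.** The C2–OMe bond is cut and the methoxy group is traced to a bromide, with the C1 oxygen carried as its silyl ether in 12. The halogen costs nothing, since it arrives with the inserted carbon. The forward step asks for a copper-mediated exchange of an aryl bromide for methoxide; the same methoxide releases the naphtholate 13 on the way.

**12 to 9 and 10.** The strategic cut removes C2 with its two bonds, C1–C2 and C2–C3, and contracts ring A to the five-membered ring of silyl enol ether 9; bromoform 10 supplies the carbon. Cuts through ring B would instead have to create the C2/C8 relationship by electronic bias in a cycloaddition. Here the relationship is a matter of connectivity: the oxygen-bearing carbon of 9 is already bonded to the ring fusion carbon next to the aryl group. The precursor is one ring atom smaller, has no halogen and derives from a simple ketone. The forward reaction must add the carbene to the enol ether only, and the adduct 11 must open with loss of bromide and a proton, not of the silyl group.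

**9 to 8.** The O–Si bond is cut to give indanone 8. The ketone has a single enolisable position, so the enol ether can form in one sense only.

**8 to 6 and 7.** The biaryl bond at C8 is cut to bromoindanone 6 and boronic acid 7. Coupling after the indanone is closed keeps the Friedel–Crafts substrate small, so ring C is never offered as a competing nucleophile. The forward step is a cross-coupling at a bromide ortho to a carbonyl group, which is activated and only moderately hindered.

**6 to 4.** The acyl–aryl bond of the five-membered ring is cut to benzyl Meldrum's acid 4. The forward acylation must go to the ring position para to methoxy and ortho to bromine; the acylation product 5 loses carbon dioxide in the flask.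

**4 to 1 and 2.** The benzylic C–C bond is cut to aldehyde 1 and Meldrum's acid 2, joined by condensation to 3 and conjugate reduction. Both are commercial, and 1 already holds bromine and methoxy in the 1,3,5-pattern that ring B needs.

## Roads not taken

**Alternative 1:** Ring B is cut at C5–C6 and C7–C8. In the forward sense the ortho-quinoid benzopyranone A2, generated in the flask, would add methoxyacetylene A3 across its diene termini. The bridged lactone would then lose its one-carbon bridge by decarboxylative cycloreversion and give tetramethoxynaphthalene A1 with ring B already aromatic; oxidative demethylation of ring A would finish 15.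
- Merits: the route is convergent, ring B and its methoxy group arrive in one operation, and only one step follows the key step.
- Weak points:
  - A2 has to be released from a pentasubstituted benzene with an aroyl group and an acetic acid chain ortho to each other, which is longer to make than the whole chosen route.
  - A3 is volatile and polymerises easily.
  - The electronically preferred bonding of the nucleophilic alkyne carbon is to the aryl-bearing terminus of A2, the more hindered one, so sterics oppose the required regiochemistry.
  - The final oxidation of A1 must select the para pair of methoxy groups in ring A over the ortho pair and over ring C.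
- Comparison: this road is better in convergence and in the short endgame. The chosen plan sets against that simple commercial starting materials and positions fixed by connectivity instead of by the polarisation of a transient diene.

**Alternative 2:** Ring B is cut at C4a–C5 and C6–C7. Vinylquinone A5 would act as an electron-poor diene, made of one quinone double bond and the exocyclic alkene, toward ketene acetal A6. The adduct would tautomerise to hydroquinone A4; loss of methanol would aromatise ring B with the C6 methoxy group in place and a mild oxidation would give 15.
- Merits: the oxidation levels fit the target well, no protecting group is needed, and the sequence after the key step is short.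
- Weak points:
  - A5 is a cross-conjugated quinone carrying a styrene, prone to dimerise and polymerise, and it must itself be made by a late oxidation.
  - A6 is a strong carbon nucleophile that reacts with quinones by Michael addition and [2+2] pathways as readily as by the wanted [4+2] mode.
  - A5 offers a second unsubstituted enone terminus next to the C4 carbonyl.
- Comparison: in step count this road could be the shortest of all. The chosen plan is longer but each step is of a known type, and it does not depend on a fragile vinylquinone reacting in one of several open modes.

**Alternative 3:** Ring B is cut at C4a–C5 and C8–C8a. Quinone A8 and silyloxydiene A9 would combine in a thermal endo Diels–Alder reaction at the unsubstituted quinone double bond to give the cis-fused adduct A7.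
- Merits: the aryl and silyloxy groups of A9 both polarise the diene toward its CH2 terminus, and the methoxy group of A8 deactivates the C4 carbonyl, so the known regiochemical rules place the aryl group peri to C1 as required. A9 comes in two steps from a simple enone, so the route is convergent and probably no longer than the chosen one.
- Weak points: they lie after the cycloaddition.
  - A7 holds three stereocentres that must all be destroyed.
  - Ring B has to be dehydrogenated to a phenol while ring A is at the quinone or hydroquinone level.
  - The C6 oxygen then has to be methylated selectively in the presence of the other oxygen functions.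
  - The silyl enol ether and the ene-dione of A7 are both prone to uncontrolled enolisation and redox exchange.
- Comparison: this road is at least as good in convergence and in the reliability of its key bond formation. The chosen plan has a cleaner endgame: no dehydrogenation, no differentiation of hydroxyl groups, and the C6 methoxy group is present from the first step.

Key step: step 5

Remark on the chemistry: 15 has no stereocentre and its biaryl axis, lacking ortho substituents on ring C, is taken as freely rotating. The only stereocentres on the route are the two of cyclopropane 11, formed racemic and destroyed in the same step.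

## Route

Step 1
Reactants: 1 3-bromo-5-methoxybenzaldehyde; 2 Meldrum's acid (2,2-dimethyl-1,3-dioxane-4,6-dione)
Product: 4 5-(3-bromo-5-methoxybenzyl)-2,2-dimethyl-1,3-dioxane-4,6-dione, via benzylidene Meldrum's acid 3 (not isolated)
Conditions: Hantzsch ester (1.1 equiv), L-proline (20 mol%), EtOH, rt
Reagents that add atoms: none
Why: Knoevenagel condensation gives alkylidene 3, whose strongly electrophilic double bond should accept hydride from the Hantzsch ester (organocatalytic reductive alkylation); the acidity of the product stops the reaction at mono-alkylation, and the aryl bromide is inert.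

Step 2
Reactants: 4 5-(3-bromo-5-methoxybenzyl)-2,2-dimethyl-1,3-dioxane-4,6-dione
Product: 6 7-bromo-5-methoxy-2,3-dihydro-1H-inden-1-one, via indanone-2-carboxylic acid 5 (not isolated)
Conditions: Sc(OTf)3 (10 mol%), MeNO2, 100 °C
Reagents that add atoms: none
Why: Intramolecular Friedel–Crafts acylation with the Lewis-acid-activated Meldrum's acid as acylating agent should occur para to the methoxy group (ortho to bromine); loss of acetone gives β-keto acid 5, which decarboxylates under the conditions. Attack ortho to methoxy is less activated and would put the methoxy group peri to the new carbonyl, so the 5-bromo-7-methoxy isomer should be minor and separable.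

Step 3
Reactants: 6 7-bromo-5-methoxy-2,3-dihydro-1H-inden-1-one; 7 3,4-dimethoxyphenylboronic acid
Product: 8 7-(3,4-dimethoxyphenyl)-5-methoxy-2,3-dihydro-1H-inden-1-one
Conditions: Pd(dppf)Cl2 (3 mol%), K2CO3, 1,4-dioxane/H2O, 90 °C
Reagents that add atoms: none
Why: Suzuki–Miyaura coupling; oxidative addition of zerovalent palladium is helped by the ortho carbonyl group, the boronic acid is electron-rich and unhindered, and carbonate is too weak a base to cause aldol self-condensation of the indanone.

Step 4
Reactants: 8 7-(3,4-dimethoxyphenyl)-5-methoxy-2,3-dihydro-1H-inden-1-one
Product: 9 tert-butyl{[4-(3,4-dimethoxyphenyl)-6-methoxy-1H-inden-3-yl]oxy}dimethylsilane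
Conditions: TBSOTf, Et3N, CH2Cl2, 0 °C
Reagents that add atoms: tert-butyldimethylsilyl trifluoromethanesulfonate, CC(C)(C)[Si](C)(C)OS(=O)(=O)C(F)(F)F
Why: Soft enolisation and O-silylation of a ketone with a single enolisable position gives the silyl enol ether in one regiochemical sense; the tert-butyldimethylsilyl group is chosen because it should survive KOtBu in the next step.

Step 5
Reactants: 9 tert-butyl{[4-(3,4-dimethoxyphenyl)-6-methoxy-1H-inden-3-yl]oxy}dimethylsilane; 10 bromoform
Product: 12 tert-butyl{[2-bromo-8-(3,4-dimethoxyphenyl)-6-methoxynaphthalen-1-yl]oxy}dimethylsilane, via dibromocyclopropane adduct 11 (not isolated)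
Conditions: KOtBu (4 equiv), slow addition of 10 (1.5–2 equiv), hexane/toluene, −20 °C to rt
Reagents that add atoms: none
Why: Dibromocarbene, formed from 10 by α-elimination with KOtBu, adds in a concerted [2+1] cheletropic fashion to the C2=C3 enol ether bond of 9, the most nucleophilic π bond in the molecule, and closes the three-membered ring of the cis-fused adduct 11. This strained bicyclo[3.1.0] system carries a silyloxy donor at its benzylic bridgehead, so it should undergo thermal disrotatory 2π-electrocyclic opening of the internal C–C bond with departure of the endo bromide, which turns the five-membered ring into the six-membered ring A as a silyloxy- and aryl-stabilised 2-bromoallyl cation. Loss of a proton from the former CH2 (C4) to the excess base aromatises ring A and gives 12; the net result is insertion of C2 between C1 and C3 with formation of the C1–C2 and C2–C3 bonds. The closest known reaction type is the dihalocarbene ring expansion of indenes and of 1-indanone silyl enol ethers to 2-halonaphthalenes and 2-halo-1-naphthol derivatives. The two stereocentres of 11 are racemic and transient, and none remains in 12. The step needs chemoselectivity for the enol ether over the methoxyarenes, secured by the far higher nucleophilicity of the silyl enol ether and by adding 10 slowly in the cold so that little carbene is left for the methoxynaphthalene product; the site of insertion is fixed by the position of the enol ether double bond. If part of the silyl group is lost during ring opening, the resulting naphthol 13 is the intermediate of step 6 and converges there.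

Step 6
Reactants: 12 tert-butyl{[2-bromo-8-(3,4-dimethoxyphenyl)-6-methoxynaphthalen-1-yl]oxy}dimethylsilane
Product: 14 8-(3,4-dimethoxyphenyl)-2,6-dimethoxynaphthalen-1-ol, via 2-bromo-1-naphthol sodium salt 13 (not isolated)
Conditions: CuI (20 mol%), NaOMe (5 equiv), MeOH/DMF, 110 °C, argon; then aq. NH4Cl
Reagents that add atoms: sodium methoxide, [Na+].[O-]C
Why: Methoxide first cleaves the aryl silyl ether to naphtholate 13, and an Ullmann-type copper-mediated substitution then exchanges the ortho bromide for methoxide, as in the known conversion of ortho-bromophenols into ortho-methoxyphenols. Naphthol 14 is air-sensitive and should be taken on at once under argon.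

Step 7
Reactants: 14 8-(3,4-dimethoxyphenyl)-2,6-dimethoxynaphthalen-1-ol
Product: 15 8-(3,4-dimethoxyphenyl)-2,6-dimethoxynaphthalene-1,4-dione
Conditions: (KSO3)2NO (Fremy's salt, 2.5 equiv), KH2PO4 buffer, acetone/H2O, 0 °C to rt
Reagents that add atoms: potassium nitrosodisulfonate, [K+].[K+].[O-]S(=O)(=O)N([O])S(=O)(=O)[O-]
Why: Teuber oxidation: one equivalent of the nitroxyl radical abstracts the phenolic hydrogen, a second couples through oxygen at the free para carbon C4, and collapse of that adduct gives the para-quinone. C2 is blocked by the methoxy group, and this mild one-electron oxidant should leave the aryl ethers of rings B and C untouched.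

## Compound list

1 | 3-bromo-5-methoxybenzaldehyde | COc1cc(Br)cc(C=O)c1 | starting material
2 | Meldrum's acid (2,2-dimethyl-1,3-dioxane-4,6-dione) | CC1(C)OC(=O)CC(=O)O1 | starting material
3 | 5-(3-bromo-5-methoxybenzylidene)-2,2-dimethyl-1,3-dioxane-4,6-dione (not isolated) | COc1cc(Br)cc(C=C2C(=O)OC(C)(C)OC2=O)c1 | intermediate
4 | 5-(3-bromo-5-methoxybenzyl)-2,2-dimethyl-1,3-dioxane-4,6-dione | COc1cc(Br)cc(CC2C(=O)OC(C)(C)OC2=O)c1 | intermediate
5 | 7-bromo-5-methoxy-1-oxo-2,3-dihydro-1H-indene-2-carboxylic acid (racemic, not isolated) | COc1cc(Br)c2c(c1)CC(C(=O)O)C2=O | intermediate
6 | 7-bromo-5-methoxy-2,3-dihydro-1H-inden-1-one | COc1cc(Br)c2c(c1)CCC2=O | intermediate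
7 | 3,4-dimethoxyphenylboronic acid | COc1ccc(B(O)O)cc1OC | starting material
8 | 7-(3,4-dimethoxyphenyl)-5-methoxy-2,3-dihydro-1H-inden-1-one | COc1cc2c(c(-c3ccc(OC)c(OC)c3)c1)C(=O)CC2 | intermediate
9 | tert-butyl{[4-(3,4-dimethoxyphenyl)-6-methoxy-1H-inden-3-yl]oxy}dimethylsilane | CC(C)(C)[Si](C)(C)OC1=CCc2cc(OC)cc(-c3ccc(OC)c(OC)c3)c12 | intermediate
10 | bromoform | BrC(Br)Br | starting material
11 | racemic cis-fused 1,1-dibromo-1a-(tert-butyldimethylsilyloxy)-2-(3,4-dimethoxyphenyl)-4-methoxy-1,1a,6,6a-tetrahydrocyclopropa[a]indene (one enantiomer drawn, not isolated) | CC(C)(C)[Si](C)(C)O[C@]12c3c(-c4ccc(OC)c(OC)c4)cc(OC)cc3C[C@H]1C2(Br)Br | intermediate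
12 | tert-butyl{[2-bromo-8-(3,4-dimethoxyphenyl)-6-methoxynaphthalen-1-yl]oxy}dimethylsilane | CC(C)(C)[Si](C)(C)Oc1c(Br)ccc2cc(OC)cc(-c3ccc(OC)c(OC)c3)c12 | intermediate
13 | 2-bromo-8-(3,4-dimethoxyphenyl)-6-methoxynaphthalen-1-ol (present as its sodium salt, not isolated) | COc1cc(-c2ccc(OC)c(OC)c2)c2c(O)c(Br)ccc2c1 | intermediate
14 | 8-(3,4-dimethoxyphenyl)-2,6-dimethoxynaphthalen-1-ol | COc1ccc2cc(OC)cc(-c3ccc(OC)c(OC)c3)c2c1O | intermediate
15 | 8-(3,4-dimethoxyphenyl)-2,6-dimethoxynaphthalene-1,4-dione | COC1=CC(=O)c2cc(OC)cc(-c3ccc(OC)c(OC)c3)c2C1=O | target

## Step count and risk

Total steps: 7. Longest linear sequence: 7 steps, from 1 to 15.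

**Step 5 (key step).** Three processes could spoil it:
- loss of the silyl group during ring opening, which frees a naphtholate that then suffers Reimer–Tiemann-type attack by the carbene;
- a second carbene addition to the electron-rich methoxynaphthalene product;
- cleavage of the enol ether by KOtBu before cyclopropanation.

The fallback sets out from 9 and comes back at 13. It separates the one-carbon insertion from the halogenation.
- Simmons–Smith cyclopropanation (Et2Zn, CH2I2) should give the racemic cis-fused 1a-(tert-butyldimethylsilyloxy)-2-(3,4-dimethoxyphenyl)-4-methoxy-1,1a,6,6a-tetrahydrocyclopropa[a]indene F1.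
- FeCl3 in DMF should open its internal bond oxidatively (Ito–Saegusa ring expansion) to 3-chloro-8-(3,4-dimethoxyphenyl)-6-methoxy-3,4-dihydronaphthalen-1(2H)-one F2.
- NaOAc in MeOH should eliminate hydrogen chloride, and the enone should tautomerise in the flask to 8-(3,4-dimethoxyphenyl)-6-methoxynaphthalen-1-ol F3.
- Amine-catalysed ortho-bromination with N-bromosuccinimide and diisopropylamine should then give 13, which enters step 6 as the free naphthol.

**Step 2.** The acylation may partition between the two positions ortho to the side chain. It may also be slow on a ring that carries bromine, so that the Meldrum's acid decomposes through its ketene before it cyclises. The fallback sets out from 7 and comes back at 8. It uses a symmetrical ring so that no regiochemical choice arises.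
- Commercial 5,7-dimethoxy-2,3-dihydro-1H-inden-1-one F4 should be demethylated selectively at the peri oxygen with BCl3 through the carbonyl chelate, giving 7-hydroxy-5-methoxy-2,3-dihydro-1H-inden-1-one F5.
- Triflic anhydride and pyridine should convert this into 6-methoxy-3-oxo-2,3-dihydro-1H-inden-4-yl trifluoromethanesulfonate F6.
- Suzuki–Miyaura coupling of F6 with 7 under the conditions of step 3 gives 8.

**Step 6.** Substitution of an electron-rich, flanked aryl bromide may be slow, protodebromination may compete, and the naphtholate may oxidise in air at the temperature needed. The fallback sets out from 12 and comes back at 15. It moves the methoxide substitution to the quinone stage, where it is an addition–elimination and needs no copper.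
- Bu4NF should remove the silyl group and give 13, isolated this time.
- (KSO3)2NO should oxidise it at C4 to 2-bromo-8-(3,4-dimethoxyphenyl)-6-methoxynaphthalene-1,4-dione F7.
- NaOMe in MeOH at 0 °C should replace the vinylic bromide at the carbon that bears it, giving 15.

This fallback also bypasses step 7.

**Step 7.** The phenoxyl radical may dimerise by C–C coupling at C4, the oxidant may attack C2 with loss of methanol toward the 1,2-quinone, and the substrate may be poorly soluble in the aqueous medium. The fallback sets out from 14 and comes back at 15. It brings in the C4 heteroatom by a two-electron electrophilic substitution.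
- Azo coupling with benzenediazonium chloride at the free para position should give 8-(3,4-dimethoxyphenyl)-2,6-dimethoxy-4-[(E)-phenyldiazenyl]naphthalen-1-ol F8.
- Reduction with Na2S2O4 should cleave the azo bond to 4-amino-8-(3,4-dimethoxyphenyl)-2,6-dimethoxynaphthalen-1-ol F9.
- Oxidation with aqueous FeCl3 should give the quinone imine, which hydrolyses to 15.

## Further compounds

F1 | step 5 | racemic cis-fused 1a-(tert-butyldimethylsilyloxy)-2-(3,4-dimethoxyphenyl)-4-methoxy-1,1a,6,6a-tetrahydrocyclopropa[a]indene (one enantiomer drawn) | CC(C)(C)[Si](C)(C)O[C@]12c3c(-c4ccc(OC)c(OC)c4)cc(OC)cc3C[C@H]1C2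
F2 | step 5 | 3-chloro-8-(3,4-dimethoxyphenyl)-6-methoxy-3,4-dihydronaphthalen-1(2H)-one (racemic) | COc1cc2c(c(-c3ccc(OC)c(OC)c3)c1)C(=O)CC(Cl)C2
F3 | step 5 | 8-(3,4-dimethoxyphenyl)-6-methoxynaphthalen-1-ol | COc1cc(-c2ccc(OC)c(OC)c2)c2c(O)cccc2c1
F4 | step 2 | 5,7-dimethoxy-2,3-dihydro-1H-inden-1-one | COc1cc(OC)c2c(c1)CCC2=O
F5 | step 2 | 7-hydroxy-5-methoxy-2,3-dihydro-1H-inden-1-one | COc1cc(O)c2c(c1)CCC2=O
F6 | step 2 | 6-methoxy-3-oxo-2,3-dihydro-1H-inden-4-yl trifluoromethanesulfonate | COc1cc(OS(=O)(=O)C(F)(F)F)c2c(c1)CCC2=O
F7 | step 6 | 2-bromo-8-(3,4-dimethoxyphenyl)-6-methoxynaphthalene-1,4-dione | COc1cc(-c2ccc(OC)c(OC)c2)c2c(c1)C(=O)C=C(Br)C2=O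
F8 | step 7 | 8-(3,4-dimethoxyphenyl)-2,6-dimethoxy-4-[(E)-phenyldiazenyl]naphthalen-1-ol | COc1cc(/N=N/c2ccccc2)c2cc(OC)cc(-c3ccc(OC)c(OC)c3)c2c1O
F9 | step 7 | 4-amino-8-(3,4-dimethoxyphenyl)-2,6-dimethoxynaphthalen-1-ol | COc1cc(N)c2cc(OC)cc(-c3ccc(OC)c(OC)c3)c2c1O
A1 | alternative 1 | 8-(3,4-dimethoxyphenyl)-1,2,4,6-tetramethoxynaphthalene | COc1cc(OC)c2cc(OC)cc(-c3ccc(OC)c(OC)c3)c2c1OC
A2 | alternative 1 | 1-(3,4-dimethoxyphenyl)-5,7,8-trimethoxy-3H-2-benzopyran-3-one | O=C1C=C2C(OC)=CC(OC)=C(OC)C2=C(c2ccc(OC)c(OC)c2)O1
A3 | alternative 1 | methoxyacetylene (methoxyethyne) | C#COC
A4 | alternative 2 | 8-(3,4-dimethoxyphenyl)-2,6,6-trimethoxy-5,6-dihydronaphthalene-1,4-diol | COc1cc(O)c2c(c1O)C(c1ccc(OC)c(OC)c1)=CC(OC)(OC)C2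
A5 | alternative 2 | 2-[1-(3,4-dimethoxyphenyl)ethenyl]-6-methoxycyclohexa-2,5-diene-1,4-dione | COC1=CC(=O)C=C(C(=C)c2ccc(OC)c(OC)c2)C1=O
A6 | alternative 2 | 1,1-dimethoxyethene | C=C(OC)OC
A7 | alternative 3 | racemic cis-fused 6-(tert-butyldimethylsilyloxy)-8-(3,4-dimethoxyphenyl)-2-methoxy-4a,5,8,8a-tetrahydronaphthalene-1,4-dione with H-4a, H-8 and H-8a all cis (endo adduct, one enantiomer drawn) | COC1=CC(=O)[C@H]2CC(O[Si](C)(C)C(C)(C)C)=C[C@@H](c3ccc(OC)c(OC)c3)[C@H]2C1=O
A8 | alternative 3 | 2-methoxy-1,4-benzoquinone | COC1=CC(=O)C=CC1=O
A9 | alternative 3 | (E)-tert-butyl{[4-(3,4-dimethoxyphenyl)buta-1,3-dien-2-yl]oxy}dimethylsilane | C=C(O[Si](C)(C)C(C)(C)C)/C=C/c1ccc(OC)c(OC)c1
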